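**Plan**

1. Ring numbering used in all comments: C1(=O), C2(CH3), C3(n-C22H45), C4(=O), C5(OCH3), C6(H). The quinone is traced back to the arene carrying OCH3 on C1, C4 and C5. That arene is traced back to a cyclohexane-1,3-dione with carbonyls at C1 and C5 and OCH3 on C4.
2. The carbocycle is cut at C3–C4 and C5–C6. The C2=C3 alkene of the resulting open-chain enone is cut by olefination, which leaves a C23 aldehyde.
3. Enabling feature: in the single six-membered ring, C6–C1–C2–C3 is the backbone of an α-methyl enone whose acetyl CH3 is C6. C4–C5 is the oxygen-bearing methine plus one ester carbon of a methoxymalonate. The 1,2,4-oxygen pattern and the adjacent methyl/docosyl pair therefore follow from how the two pieces are bonded.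
4. Forward: alcohol, aldehyde, enone (chain joined), then a one-flask [3+3] annulation closes the only ring. Ester removal follows, then aromatisation with O-methylation, which installs the C5 methoxyl. Oxidative demethylation of the para pair C1/C4 finishes the route, and the malonate's own methoxyl is lost there.
5. Stereochemistry: the target has no stereocentre. The enone geometry and the three sp3 centres of the annulation product are transient and are erased when the ring becomes aromatic.

Key step: step 3

Assumption: the three purchased compounds are catalogue items; the cyclic 1,3-diones are drawn as diketo tautomers although they should be largely enolised, and their sp3 centres are left undefined because each is expected as a diastereomer mixture.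

**Step 1**
Reactants: 1 tricosan-1-ol
Product: 2 tricosanal
Conditions: 2-iodoxybenzoic acid (IBX, 1.5 equiv), EtOAc, 80 °C
Reagents that add atoms: none
Why: IBX oxidation of a primary alcohol stops at the aldehyde, and hot ethyl acetate dissolves the waxy C23 alcohol while the oxidant and its reduced form stay insoluble and are filtered off.

**Step 2**
Reactants: 2 tricosanal; 3 diethyl (3-oxobutan-2-yl)phosphonate
Product: 4 (E)-3-methylhexacos-3-en-2-one
Conditions: 3, NaH, THF, 0 °C; then 2, 0 to 45 °C; 1 M HCl quench
Reagents that add atoms: none
Why: Horner–Wadsworth–Emmons olefination, in which the stabilised α-methyl β-ketophosphonate anion adds reversibly to the unhindered aldehyde and collapses through the less crowded oxaphosphetane to the (E)-trisubstituted enone, and any (Z)-isomer is harmless because the geometry is lost in step 3.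

**Step 3**
Reactants: 4 (E)-3-methylhexacos-3-en-2-one; 5 dimethyl 2-methoxymalonate
Product: 7 methyl 2-docosyl-1-methoxy-3-methyl-4,6-dioxocyclohexane-1-carboxylate (diastereomer mixture), via acyclic keto diester 6 (not isolated)
Conditions: 5 (1.5 equiv), NaOCH3 (1.2 equiv), CH3OH–THF, reflux; then 1 M HCl, 0 °C
Reagents that add atoms: none
Why: Methoxide generates the anion of 5, whose carbon adds to the β-carbon of 4 (C3–C4 bond) to give keto diester 6; proton exchange then produces the enolate of the acetyl CH3, which displaces methoxide from one ester group (C5–C6 bond). The closest known reaction type is the Michael–Claisen (Dieckmann-type) annulation of malonic esters with alk-3-en-2-ones, the standard entry to 5-alkylcyclohexane-1,3-diones, run here with a 2-alkoxymalonate as donor. The one ring closes in the 6-(enolendo)-exo-trig mode, and both reversible bond formations are pulled forward because 7 leaves the equilibria as its stabilised 1,3-dione enolate, hence the full equivalent of base. C2, C3 and C4 become stereocentres with no controlling element beyond equilibration at C2, and none is needed, since all three are sp2 again after step 5. The selectivity that matters is regiochemical and is built into the bonding pattern of the partners: the stabilised carbanion prefers 1,4-addition over reversible 1,2-addition, and in 6 only the CH3-derived enolate reaches an ester through a six-membered transition state, the C2 enolate being limited to a four-membered one. Should that minor path shift a CO2CH3 group from C4 to C2, or should methoxide strip one ester from 6 before closure, the material would still converge on the same dione after step 4.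

**Step 4**
Reactants: 7 methyl 2-docosyl-1-methoxy-3-methyl-4,6-dioxocyclohexane-1-carboxylate
Product: 9 5-docosyl-4-methoxy-6-methylcyclohexane-1,3-dione (diastereomer mixture), via keto acid 8 (not isolated)
Conditions: KOH (5 equiv), CH3OH–H2O, reflux; then 6 M HCl to pH 1, 80 °C
Reagents that add atoms: none
Why: Ester saponification followed by β-keto acid decarboxylation, the usual finish of malonate–enone annulations: in base the ring is shielded as its 1,3-dione enolate so hydroxide attacks the ester, on acidification keto acid 8 loses CO2 through a cyclic six-centre transition state, and the C4 centre so formed is uncontrolled and erased in step 5.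

**Step 5**
Reactants: 9 5-docosyl-4-methoxy-6-methylcyclohexane-1,3-dione
Product: 10 3-docosyl-1,2,5-trimethoxy-4-methylbenzene
Conditions: I2 (2.2 equiv), CH3OH–toluene, reflux
Reagents that add atoms: methanol, CO
Why: Iodine–methanol aromatisation of a cyclohexane-1,3-dione, in which HI-catalysed enol-ether formation at both carbonyls, α-iodination and loss of HI supply the missing ring C=C bond, and tautomerisation gives the resorcinol dimethyl ether with the C4 methoxyl carried through, removing all three sp3 centres.

**Step 6**
Reactants: 10 3-docosyl-1,2,5-trimethoxy-4-methylbenzene
Product: 11 3-docosyl-5-methoxy-2-methylcyclohexa-2,5-diene-1,4-dione (target)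
Conditions: (NH4)2Ce(NO3)6 (2.5 equiv), CH3CN–CH2Cl2–H2O, 0 °C, 10 added to the oxidant
Reagents that add atoms: water, O
Why: Oxidative demethylation of a 1,4-dimethoxyarene by tetravalent cerium, in which two one-electron oxidations with capture of water at C1 and C4, the only para-related pair of methoxy-bearing carbons, release two CH3OH and leave the C5 methoxyl as the vinylogous ester of a 2-methoxy-1,4-benzoquinone.

**Compound list**

1 | tricosan-1-ol | CCCCCCCCCCCCCCCCCCCCCCCO | starting material
2 | tricosanal | CCCCCCCCCCCCCCCCCCCCCCC=O | intermediate
3 | diethyl (3-oxobutan-2-yl)phosphonate (racemic) | CCOP(=O)(OCC)C(C)C(C)=O | starting material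
4 | (E)-3-methylhexacos-3-en-2-one | CCCCCCCCCCCCCCCCCCCCCC/C=C(\C)C(C)=O | intermediate
5 | dimethyl 2-methoxymalonate | COC(=O)C(OC)C(=O)OC | starting material
6 | dimethyl 2-methoxy-2-(3-methyl-2-oxohexacosan-4-yl)propanedioate (diastereomer mixture) | COC(=O)C(OC)(C(=O)OC)C(CCCCCCCCCCCCCCCCCCCCCC)C(C)C(C)=O | intermediate
7 | methyl 2-docosyl-1-methoxy-3-methyl-4,6-dioxocyclohexane-1-carboxylate (diastereomer mixture) | COC(=O)C1(OC)C(CCCCCCCCCCCCCCCCCCCCCC)C(C)C(=O)CC1=O | intermediate
8 | 2-docosyl-1-methoxy-3-methyl-4,6-dioxocyclohexane-1-carboxylic acid (diastereomer mixture) | OC(=O)C1(OC)C(CCCCCCCCCCCCCCCCCCCCCC)C(C)C(=O)CC1=O | intermediate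
9 | 5-docosyl-4-methoxy-6-methylcyclohexane-1,3-dione (diastereomer mixture) | COC1C(CCCCCCCCCCCCCCCCCCCCCC)C(C)C(=O)CC1=O | intermediate
10 | 3-docosyl-1,2,5-trimethoxy-4-methylbenzene | CCCCCCCCCCCCCCCCCCCCCCc1c(C)c(OC)cc(OC)c1OC | intermediate
11 | 3-docosyl-5-methoxy-2-methylcyclohexa-2,5-diene-1,4-dione | CCCCCCCCCCCCCCCCCCCCCCC1=C(C)C(=O)C=C(OC)C1=O | target

Total step count: 6. Longest linear sequence: 6 steps (1, 2, 4, 7, 9, 10, 11).

**Steps most likely to fail**

**Step 3.**
- Risk: the conjugate addition is reversible and must build a fully substituted carbon next to two tertiary ones. Retro-addition, γ-deprotonation and self-condensation of the enone may therefore outrun ring closure.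
- Fallback: it sets out from 4 and 5 and comes back to the route at 7, forming the same two bonds in separate, kinetically controlled operations.
- Malonate 5 would be O-silylated (Me3SiOTf, Et3N, Et2O, 0 °C) to the ketene silyl acetal methyl 2,3-dimethoxy-3-[(trimethylsilyl)oxy]prop-2-enoate F1.
- F1 would be added to 4 in a TiCl4-promoted Mukaiyama–Michael reaction (CH2Cl2, −40 °C). This addition does not revert under the reaction conditions, and aqueous work-up should allow keto diester 6 to be isolated.
- Kinetic deprotonation of the acetyl CH3 of 6 with LiN(SiMe3)2 (2.2 equiv, THF, −78 to 0 °C) would then close the C5–C6 bond as a separate Claisen condensation. The C2 enolate needed for retro-addition should not build up under these conditions.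

**Step 5.**
- Risk: the ring may aromatise by loss of methanol from C4 instead of by dehydrogenation, which would delete the C4 oxygen. The two ring oxygens may also be only partly etherified.
- Fallback: it sets out from 9 and comes back at 10.
- Double O-silylation (Me3SiOTf, Et3N, CH2Cl2, 0 °C) should give [(5-docosyl-4-methoxy-6-methylcyclohexa-1,3-diene-1,3-diyl)bis(oxy)]bis(trimethylsilane) F2. It is drawn with ring double bonds C4=C5 and C6=C1; the isomeric diene would lead to the same arene. In F2 the C4 methoxyl sits on an sp2 carbon and can no longer be eliminated.
- Dehydrogenation of this cyclohexa-1,3-diene with DDQ (toluene, 0 °C) should give [(5-docosyl-4-methoxy-6-methyl-1,3-phenylene)bis(oxy)]bis(trimethylsilane) F3.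
- Desilylative alkylation of F3 (CsF, CH3I, DMF, room temperature) would give 10. The same closing alkylation would also complete the etherification of crude material from step 5.

**Step 4.**
- Risk: hydroxide may attack the neopentyl-type ester only slowly, and retro-Claisen opening of the ring may compete during prolonged heating in base.
- Fallback: it sets out from 7 and comes back at 9, and it makes no new compound.
- The ester would be removed by Krapcho dealkoxycarbonylation (LiCl, DMSO–H2O, 150 °C).
- Chloride cleaves the unhindered O–CH3 bond by SN2 attack instead of approaching the shielded acyl carbon, and the carboxylate loses CO2 in the same flask. The ring carbonyls never meet hydroxide.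

**Further compounds**

F1 | step 3 | methyl 2,3-dimethoxy-3-[(trimethylsilyl)oxy]prop-2-enoate (alkene geometry not defined) | COC(=O)C(OC)=C(OC)O[Si](C)(C)C
F2 | step 5 | [(5-docosyl-4-methoxy-6-methylcyclohexa-1,3-diene-1,3-diyl)bis(oxy)]bis(trimethylsilane) (diastereomer mixture) | COC1=C(O[Si](C)(C)C)C=C(O[Si](C)(C)C)C(C)C1CCCCCCCCCCCCCCCCCCCCCC
F3 | step 5 | [(5-docosyl-4-methoxy-6-methyl-1,3-phenylene)bis(oxy)]bis(trimethylsilane) | COc1c(O[Si](C)(C)C)cc(O[Si](C)(C)C)c(C)c1CCCCCCCCCCCCCCCCCCCCCC
F0 | step 4 | none | none
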